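Your vessel is closed, stirred and held at one temperature, and it sends starting material down two outlets, to target and to side product.

| setting | west | south-west | south | flask |
|---|---|---|---|---|
| starting material | 1.1 M | 1.8 M | 0.80 M | 0.80 M |
| coupling partner | 1.5 equiv | 1.5 equiv | 1.5 equiv | 1.50 equiv |
| catalyst | 0.2 mol% | 0.2 mol% | 0.1 mol% | 0.2 mol% |
| remark | run made earlier | run made earlier | run made earlier |  |
| time |  |  |  | 3.0 d |

- west (time / h: target / %, side product / %): 2.50: 22.6, 73.3; 6.00: 24.2, 74.4; 12.0: 23.9, 77.1; 20.0: 22.2, 77.1; 25.0: 21.9, 75.6; 30.0: 23.5, 77.7; 40.0: 22.7, 76.8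
- south-west (time / h: target / %, side product / %): 3.00: 42.8, 57.2; 5.00: 42.2, 59.6; 8.00: 42.0, 58.1; 12.0: 42.3, 57.6; 20.0: 40.8, 56.9; 30.0: 42.6, 60.2; 40.0: 41.6, 56.6
- south (time / h: target / %, side product / %): 3.00: 6.2, 80.4; 6.00: 7.9, 90.0; 12.0: 7.4, 92.7; 25.0: 8.1, 93.0; 40.0: 7.8, 92.1

(readings scatter by 1 percentage point)



1. ratio of target to side product at 10 min
2. ratio of target to side product at 3.0 d
3. which of target and side product there is more of at 3.0 d

In the runs the two products add up to about the charge and stand flat from 12.0 h on. So read target's share of the two there: 7.74% south, 22.9% west, 42.0% south-west.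

My first guess treats them as parallel drains, with target over side product equal to a constant times catalyst concentration times coupling partner concentration. With the partner taken at its charge, the south run gives 87.4 L^2 mol⁻², and that puts the flask near 0.168.

But south-west gives less than south, 74.4 L^2 mol⁻², and the weak link is the partner, which I assume one target consumes one for one. So work with the fraction left. The logarithm of partner charged over partner left, divided by catalyst concentration and side product concentration, gives 89.7 L^2 mol⁻², 88.8 L^2 mol⁻² and 87.3 L^2 mol⁻². Their mean, 88.6 L^2 mol⁻², I call the pull, a selectivity factor.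

For the flask the pull gives a starting ratio of 0.170, my value at 10 min. Solving for the end by two passes gives 14.0% target, a ratio of 0.162.

The forecast says 0.17 (0.12 to 0.25) at 10 min, 0.17 (0.145 to 0.2) at 3.0 d, and more side product, on the grounds that “target and side product do not interconvert and the split is kinetic”. It holds the ratio level, where mine falls slightly.

The flask gives 0.170 at 10 min and 0.163 at 3.0 d, with 14.0% target and 86.0% side product.

    starting material + catalyst ⇌ catalyst + intermediate (K = 0.369, k = 0.358 L mol⁻¹ s⁻¹)
    coupling partner + catalyst + intermediate → catalyst + target (k = 0.138 L² mol⁻² s⁻¹)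
    intermediate → side product (k = 0.00155 s⁻¹)

In the flask both steps out of the intermediate ran while starting material lasted, and at 0.300 d 0.0603% of it stood. By 0.300 d the step to target had 99.9% of its turnover up to 3.0 d behind it, and at 3.00 d target stood at 14.0% with coupling partner at 90.7% of its charge. The flask's own pull comes to 89.0 L^2 mol⁻². The same flask with 0.8 mol% catalyst has a pull of 89.0 L^2 mol⁻² and ends at a ratio of 0.595, above 0.2, the top of the forecast's range for this flask. That neighbour ends with 62.7% side product.

(The runs were computed for an exercise.)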